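The data come from a simulation with made-up constants, noise included.

- Slowness is not what holds maple back, so the hunch that waiting will help fails on the readings: target reads 73.3% at 4.00 min and 72.6% at 8.00 min, against a scatter of 0.5 percentage points, with starting material still at 27.8%.

| flask | starting material | second substrate | capture agent | free enzyme | temperature | remark | time |
|---|---|---|---|---|---|---|---|
| maple | 0.050 M | 0.0525 M | 5 mM | 25 µM | 37 °C | the very flask that is asked about, followed so far |  |
| birch | 0.050 M | 0.0525 M | 2.5 mM | 25 µM | 43 °C | run made earlier |  |
| flask | 0.050 M | 0.0525 M | 5.00 mM | 25 µM | 37 °C |  | 8.0 min |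

- maple (time / min: target / %, starting material / %): 0.667: 57.1, 42.2; 2.00: 72.0, 27.5; 4.00: 73.3, 27.7; 6.00: 72.8, 26.5; 8.00: 72.6, 27.8
- birch (time / min: target / %, starting material / %): 1.00: 86.4, 13.2; 2.50: 89.0, 10.7; 3.00: 89.7, 10.3; 5.00: 89.5, 9.2; 6.00: 90.1, 10.8

(readings scatter by 0.5 percentage points)

- grey: change nothing and wait 15 min more
- red: at 8.0 min add free enzyme, 100% of the amount charged, then wait 15 min
- ochre: at 8.0 min add second substrate, 100% of the amount charged, then wait 15 min

- additions leave the volume as it is
- a reading or a percentage of target counts all its forms, free or not

- target, in percent of the starting material first charged, at 8.0 min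
- the option that brings most further target ("none" if no option brings more than 2 percentage points) (grey / red / ochre / none)
- target present, in percent of the starting material first charged, after red
- target present, in percent of the starting material first charged, after ochre

- Birch, at 43 °C and with half the capture agent, reads higher, 90.1%; that suits an enzyme removed by capture agent, though the temperature moved too.
- The reckoning here takes the short-lived enzyme forms in steady state. At each passage second substrate B carries the enzyme on and capture agent T removes it, so dB/dE = −S·B/T, with E the enzyme lost.
- In maple T stays near its charge, 5 mM against 25 µM of enzyme, so ln(B at start / B at end) = S·E/T.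
- Maple's plateau, read as the mean 72.9% of its last three readings, leaves B at 16.0 mM. That is a fall in ln B of 1.19 for the whole enzyme charge, so S = 237, the second substrate consumed per enzyme lost at equal B and T, a selectivity factor read at 37 °C with the scatter of the readings.
- On this reckoning the flask has 72.9% at 8.0 min and no working enzyme, so grey and ochre stay there.
- Red restores E, so ln B falls again by 1.19, taking B to 4.91 mM and target to 95.2%. That gain of 22 points clears the margin, and the 47.6 mM reacted fits within the 0.050 M charged.
- The forecast gives 72.7% now, red as best, 85% after red and 72.9% after ochre, on the ground “Fresh enzyme buys the same integrated catalysis again”, and it parts from the reckoning here on red.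
- The flask gives 72.9% at 8.0 min, red as best with a gain of 22 points, 95.2% after red against 95.2% from S = 237, and 72.9% after ochre.

    ternary complex → free enzyme + target (k = 51.0 /s, Ea = 76.0 kJ/mol)
    free enzyme → unfolded enzyme (k = 2.20 × 10⁻⁴ /s, Ea = 191 kJ/mol)
    starting material + free enzyme ⇌ starting complex (K = 390 /M, k = 76000 /M/s, Ea = 17.0 kJ/mol, ΔH = −42.0 kJ/mol)
    second substrate + starting complex ⇌ ternary complex (K = 790 /M, k = 1.30 × 10⁵ /M/s, Ea = 23.0 kJ/mol, ΔH = −66.0 kJ/mol)
    free enzyme + target ⇌ idle complex, settled at all times (K = 180 /M, ΔH = −9.00 kJ/mol)
    capture agent + starting complex → trapped intermediate (k = 130 /M/s, Ea = 40.0 kJ/mol)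
    crystals ⇌ target, rate k7*(cs7 - [target]) while solid is left; crystals form when [target] > cs7 (solubility = 25.0 mM, k = 0.160 /s)
    (constants at 37 °C)

- By the capture step alone, with charges as given, starting complex has a half-life of 1.1 s, while free enzyme has 53 min by unfolding alone. At 8.00 min the flask holds >99.9% of its catalyst charge as trapped intermediate and 0.0187% as unfolded enzyme.
- In a neighbour flask, with 0.032 M of second substrate and the other charges as in the flask, S gives the same fall of 1.19 in ln B, so B ends at 9.78 mM and target at 44.4%. The computed neighbour flask has 44.4%.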